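**Plan**

1. Locants: ring A is the stilbene-bearing dihydrobenzofuran (O1, C2, C3, C3a, C4–C7, C7a); ring B is the catechol-bearing one (primed). The benzene of ring B (C3a', C4', C5', C6', C7', C7a') carries O1', C3', the C4' oxygen and C3 of ring A, which is the substitution pattern a diyne-plus-alkyne cyclotrimerisation delivers.
2. Retrosynthesis: the eight phenols are unmasked last (seven O–Me bonds, and C4'–O from C4'–SiMe3). Then C3a'–C7a', C4'–C5' and C6'–C7' are cut together, giving a ring A 3-ethynyl unit and a 1,6-diyne (ethynyl ether and silylalkyne ends) held by the O1'–C2'–C3' tether.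
3. Further cuts: the diyne at C2'–C3' and at O1'–C(alkyne); ring A at C2–C3, at the C6–vinyl bond and at C3–C(alkyne).
4. Forward: the dihydrofuran of ring A closes first (rhodium-carbenoid C–H insertion), then stilbene (Heck) and alkyne (Ohira–Bestmann). The diyne chain is joined at C2'–C3' (allenylzinc addition) and O-ethynylated. One ruthenium-catalysed [2+2+2] closes the benzene and the dihydrofuran of ring B, and demethylation with C–Si to C–O exchange ends the route.
5. Stereochemistry: C2 from the chiral Rh2 catalyst, C3 by equilibration to trans; C3' by chirality transfer from an (R)-propargylic alcohol made by catalytic asymmetric alkynylation, C2' by the anti-selective cyclic addition; the E-alkene from the Heck reaction; the cycloaddition creates no stereocentre.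

Key step: step 17

Assumption: (S,S)-ProPhenol is taken to give the (R)-propargylic alcohol in step 11 and Rh2(S-PTTL)4 the (2R)-configured ring in step 7; if either sense is the opposite, the mirror-image ligand or catalyst is used with no other change.

**Ring A alkyne**

Step 1
Reactants: 1 4-bromo-2,6-difluorobenzaldehyde
Product: 2 4-bromo-2-fluoro-6-methoxybenzaldehyde
Conditions: NaOMe (1.05 equiv), MeOH, 0 °C → rt
Reagents that add atoms: sodium methoxide, [Na+].[O-]C
Why: Nucleophilic aromatic substitution (SNAr) at a fluoride ortho to the formyl group, the first methoxy group then deactivating the ring so that one equivalent of methoxide stops at the mono-ether.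

Step 2
Reactants: 2 4-bromo-2-fluoro-6-methoxybenzaldehyde; 3 4-methoxybenzyl alcohol
Product: 4 4-bromo-2-methoxy-6-[(4-methoxyphenyl)methoxy]benzaldehyde
Conditions: NaH, THF, 0 °C → rt
Reagents that add atoms: none
Why: A second SNAr, by the sodium alkoxide of 3 on the remaining formyl-activated fluoride, installs the benzylic O–CH2 group whose C–H bond later becomes C2–H and whose aryl ring becomes the 2-(4-methoxyphenyl) group.

Step 3
Reactants: 4 4-bromo-2-methoxy-6-[(4-methoxyphenyl)methoxy]benzaldehyde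
Product: 5 rac-1-{4-bromo-2-methoxy-6-[(4-methoxyphenyl)methoxy]phenyl}-2,2,2-trichloroethan-1-ol
Conditions: Cl3CCO2Na, Cl3CCO2H, DMF, rt
Reagents that add atoms: sodium trichloroacetate, [Na+].[O-]C(=O)C(Cl)(Cl)Cl
Why: Decarboxylative trichloromethylation (Corey–Link conditions) in which the trichloromethyl anion released from the carboxylate adds to the non-enolisable aldehyde, the new carbinol centre forming as a racemate that step 4 removes.

Step 4
Reactants: 5 rac-1-{4-bromo-2-methoxy-6-[(4-methoxyphenyl)methoxy]phenyl}-2,2,2-trichloroethan-1-ol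
Product: 6 2-{4-bromo-2-methoxy-6-[(4-methoxyphenyl)methoxy]phenyl}acetic acid
Conditions: NaBH4, NaOH, t-BuOH–H2O, 55 °C; then aq. HCl
Reagents that add atoms: sodium hydroxide, [Na+].[OH-]
Why: Jocic-type reductive homologation in which the alkoxide closes to a gem-dichloroepoxide, borohydride opens it at the benzylic carbon and hydroxide hydrolyses the resulting acyl chloride, so that the former aldehyde carbon ends as the CH2 of an arylacetic acid.

Step 5
Reactants: 6 2-{4-bromo-2-methoxy-6-[(4-methoxyphenyl)methoxy]phenyl}acetic acid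
Product: 7 methyl 2-{4-bromo-2-methoxy-6-[(4-methoxyphenyl)methoxy]phenyl}acetate
Conditions: MeI, K2CO3, DMF, rt
Reagents that add atoms: iodomethane, CI
Why: SN2 O-methylation of the carboxylate gives the ester needed for diazo transfer.

Step 6
Reactants: 7 methyl 2-{4-bromo-2-methoxy-6-[(4-methoxyphenyl)methoxy]phenyl}acetate
Product: 8 methyl 2-diazo-2-{4-bromo-2-methoxy-6-[(4-methoxyphenyl)methoxy]phenyl}acetate
Conditions: 4-acetamidobenzenesulfonyl azide, DBU, MeCN, 0 °C → rt
Reagents that add atoms: 4-acetamidobenzenesulfonyl azide, CC(=O)Nc1ccc(cc1)S(=O)(=O)N=[N+]=[N-]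
Why: Regitz diazo transfer from the sulfonyl azide to the DBU-generated ester enolate gives the donor/acceptor diazo compound.

Step 7
Reactants: 8 methyl 2-diazo-2-{4-bromo-2-methoxy-6-[(4-methoxyphenyl)methoxy]phenyl}acetate
Product: 9 methyl (2R,3S)-6-bromo-4-methoxy-2-(4-methoxyphenyl)-2,3-dihydro-1-benzofuran-3-carboxylate (cis)
Conditions: Rh2(S-PTTL)4 [dirhodium tetrakis(N-phthaloyl-(S)-tert-leucinate)] (2 mol %), toluene, −60 → −20 °C
Reagents that add atoms: none
Why: Intramolecular 1,5 C–H insertion of the rhodium carbenoid into the benzylic O–CH2 bond, which is activated by oxygen and by the 4-methoxyphenyl ring and therefore preferred over the methoxy C–H, forms C2–C3 and closes the dihydrofuran, the chiral carboxylate ligands choosing one enantiotopic hydrogen so that C2 is set R with the ester cis (C3 S).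

Step 8
Reactants: 9 methyl (2R,3S)-6-bromo-4-methoxy-2-(4-methoxyphenyl)-2,3-dihydro-1-benzofuran-3-carboxylate
Product: 10 methyl (2R,3R)-6-bromo-4-methoxy-2-(4-methoxyphenyl)-2,3-dihydro-1-benzofuran-3-carboxylate (trans)
Conditions: NaOMe (0.3 equiv), MeOH, rt
Reagents that add atoms: none
Why: Base-mediated epimerisation of the ester α-carbon C3 through its enolate leads to the thermodynamically preferred trans isomer (C3 R), while C2 is untouched because expulsion of the ring oxygen from the enolate would be a stereoelectronically disfavoured 5-endo process.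

Step 9
Reactants: 10 methyl (2R,3R)-6-bromo-4-methoxy-2-(4-methoxyphenyl)-2,3-dihydro-1-benzofuran-3-carboxylate; 11 4-methoxystyrene
Product: 12 methyl (2R,3R)-4-methoxy-2-(4-methoxyphenyl)-6-[(E)-2-(4-methoxyphenyl)ethenyl]-2,3-dihydro-1-benzofuran-3-carboxylate
Conditions: Pd(OAc)2, P(o-tol)3, Et3N, DMF, 100 °C
Reagents that add atoms: none
Why: Mizoroki–Heck reaction of the aryl bromide with the styrene, in which syn insertion and syn β-hydride elimination give the E-stilbene and the amine base leaves the trans ester as it is.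

Step 10
Reactants: 12 methyl (2R,3R)-4-methoxy-2-(4-methoxyphenyl)-6-[(E)-2-(4-methoxyphenyl)ethenyl]-2,3-dihydro-1-benzofuran-3-carboxylate
Product: 14 (2R,3R)-3-ethynyl-4-methoxy-2-(4-methoxyphenyl)-6-[(E)-2-(4-methoxyphenyl)ethenyl]-2,3-dihydro-1-benzofuran, via trans-3-carbaldehyde 13 (not isolated)
Conditions: i-Bu2AlH (DIBAL-H, 1.1 equiv), CH2Cl2, −78 °C; then MeOH; then dimethyl (1-diazo-2-oxopropyl)phosphonate, K2CO3, MeOH, −78 °C → rt
Reagents that add atoms: dimethyl (1-diazo-2-oxopropyl)phosphonate, CC(=O)C(=[N+]=[N-])P(=O)(OC)OC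
Why: Partial reduction of the ester at −78 °C stops at the aluminium hemiacetal, which releases aldehyde 13 on adding methanol, and Ohira–Bestmann (Seyferth–Gilbert) homologation converts it in the same flask into the terminal alkyne, C3 staying trans because any enolisation of 13 returns to the more stable isomer.

**Diyne**

Step 11
Reactants: 15 3,5-dimethoxybenzaldehyde; 16 trimethylsilylacetylene
Product: 17 (1R)-1-(3,5-dimethoxyphenyl)-3-(trimethylsilyl)prop-2-yn-1-ol
Conditions: (S,S)-ProPhenol (10 mol %), Ph3P=O (20 mol %), Me2Zn (3 equiv), toluene, 0 °C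
Reagents that add atoms: none
Why: Catalytic asymmetric alkynylation in which the dinuclear zinc–ProPhenol complex binds aldehyde and alkynylzinc and delivers the alkynyl group to one face of the aldehyde, setting the carbinol centre R.

Step 12
Reactants: 17 (1R)-1-(3,5-dimethoxyphenyl)-3-(trimethylsilyl)prop-2-yn-1-ol
Product: 18 (1R)-1-(3,5-dimethoxyphenyl)-3-(trimethylsilyl)prop-2-yn-1-yl methanesulfonate
Conditions: MsCl, Et3N, CH2Cl2, −78 °C; used crude
Reagents that add atoms: methanesulfonyl chloride, CS(=O)(=O)Cl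
Why: O-Sulfonylation at low temperature forms the leaving group without touching the stereocentre (retention), and the labile benzylic propargylic mesylate is used at once.

Step 13
Reactants: 18 (1R)-1-(3,5-dimethoxyphenyl)-3-(trimethylsilyl)prop-2-yn-1-yl methanesulfonate; 19 3,4-dimethoxybenzaldehyde
Product: 21 (1S,2S)-1-(3,4-dimethoxyphenyl)-2-(3,5-dimethoxyphenyl)-4-(trimethylsilyl)but-3-yn-1-ol, via allenylzinc 20 (not isolated)
Conditions: Pd(OAc)2 (5 mol %), PPh3 (5 mol %), Et2Zn (3 equiv), THF, −78 → −20 °C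
Reagents that add atoms: none
Why: Zerovalent palladium displaces the mesylate anti (SN2') to an allenylpalladium species, ethyl exchange with Et2Zn gives the configurationally defined allenylzinc 20, and its cyclic SE2' addition to the aldehyde forms the new C–C bond anti to the departed mesylate (the propargylic carbon, future C3', becomes S by chirality transfer) with the two aryl groups apart in the six-membered transition state (anti adduct, the carbinol carbon, future C2', becomes S).

Step 14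
Reactants: 21 (1S,2S)-1-(3,4-dimethoxyphenyl)-2-(3,5-dimethoxyphenyl)-4-(trimethylsilyl)but-3-yn-1-ol
Product: 22 (1S,2S)-1-(3,4-dimethoxyphenyl)-2-(3,5-dimethoxyphenyl)-4-(trimethylsilyl)but-3-yn-1-yl formate
Conditions: HCO2H, DCC, DMAP (cat.), CH2Cl2, 0 °C → rt
Reagents that add atoms: formic acid, OC=O
Why: Steglich-type formylation acylates the hindered secondary alcohol under conditions that never generate the alkoxide, which could undergo retro-addition or attack the alkynylsilane, and the configuration at both centres is retained.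

Step 15
Reactants: 22 (1S,2S)-1-(3,4-dimethoxyphenyl)-2-(3,5-dimethoxyphenyl)-4-(trimethylsilyl)but-3-yn-1-yl formate
Product: 23 {(3S,4S)-4-[(2,2-dichloroethenyl)oxy]-4-(3,4-dimethoxyphenyl)-3-(3,5-dimethoxyphenyl)but-1-yn-1-yl}trimethylsilane
Conditions: PPh3 (3 equiv), CCl4, THF, 60 °C
Reagents that add atoms: carbon tetrachloride, ClC(Cl)(Cl)Cl
Why: Wittig-type dichloromethylenation in which Ph3P=CCl2, formed from PPh3 and CCl4, olefinates the aldehyde-like formate carbonyl to the 2,2-dichlorovinyl ether under neutral conditions.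

Step 16
Reactants: 23 {(3S,4S)-4-[(2,2-dichloroethenyl)oxy]-4-(3,4-dimethoxyphenyl)-3-(3,5-dimethoxyphenyl)but-1-yn-1-yl}trimethylsilane
Product: 25 {(3S,4S)-4-(3,4-dimethoxyphenyl)-3-(3,5-dimethoxyphenyl)-4-(ethynyloxy)but-1-yn-1-yl}trimethylsilane, via lithium alkoxyacetylide 24 (not isolated)
Conditions: n-BuLi (2.1 equiv), Et2O, −78 °C; then aq. NH4Cl, −78 → 0 °C; cold filtration through Et3N-deactivated silica, used at once
Reagents that add atoms: none
Why: Dehydrochlorination followed by chlorine–lithium exchange converts the dichlorovinyl ether into lithium alkoxyacetylide 24, these fast processes at −78 °C outrunning deprotonation of the hindered tertiary C3'–H, and buffered protonation gives the heat-sensitive ethynyl ether, which is used without storage.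

**Union and end-game**

Step 17
Reactants: 25 {(3S,4S)-4-(3,4-dimethoxyphenyl)-3-(3,5-dimethoxyphenyl)-4-(ethynyloxy)but-1-yn-1-yl}trimethylsilane; 14 (2R,3R)-3-ethynyl-4-methoxy-2-(4-methoxyphenyl)-6-[(E)-2-(4-methoxyphenyl)ethenyl]-2,3-dihydro-1-benzofuran
Product: 26 {(2S,3S)-2-(3,4-dimethoxyphenyl)-3-(3,5-dimethoxyphenyl)-6-[(2R,3R)-4-methoxy-2-(4-methoxyphenyl)-6-[(E)-2-(4-methoxyphenyl)ethenyl]-2,3-dihydro-1-benzofuran-3-yl]-2,3-dihydro-1-benzofuran-4-yl}trimethylsilane
Conditions: Cp*RuCl(cod) [chloro(pentamethylcyclopentadienyl)(1,5-cyclooctadiene)ruthenium] (10 mol %), ClCH2CH2Cl, 20–25 °C, slow addition of 25 to 14 (1.3 equiv) and catalyst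
Reagents that add atoms: none
Why: Proposed new method: divalent ruthenium in Cp*RuCl(cod) loses cyclooctadiene and binds both alkynes of 25, oxidative cyclisation joins the oxygen-bearing alkyne carbon to the alkyne carbon on C3' (C3a'–C7a') to give a ruthenacycle fused to the nascent dihydrofuran, the terminal alkyne of 14 then inserts at the unsubstituted CH terminus (C6'–C7') and reductive elimination forms C4'–C5' and releases the arene. The closest known reaction type is the Cp*RuCl-catalysed [2+2+2] cycloaddition of 1,6-diynes with terminal alkynes, which accepts silylalkynes and alkynyl ethers as partners and places the alkyne substituent meta to a substituent on a diyne terminus; what lacks precedent is an ethynyl ether as one terminus of the diyne itself. The dihydrofuran of ring B closes as the five-membered ring made by the oxidative coupling of the tethered diyne, and the benzene closes by the formal [2+2+2] union of the three alkynes. No stereocentre is formed, and C2, C3, C2' and C3' are spectators under neutral conditions at ambient temperature, which also keeps the ethynyl ether below the temperature of its retro-ene loss of ketene. The only selectivity needed is the orientation of 14 (C3 of ring A at C6' and not at C5'), secured by the bulky trimethylsilyl group on the future C4' and the branched C3 substituent keeping apart in the ruthenacycle, while slow addition of 25 suppresses its self-trimerisation.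

Step 18
Reactants: 26 {(2S,3S)-2-(3,4-dimethoxyphenyl)-3-(3,5-dimethoxyphenyl)-6-[(2R,3R)-4-methoxy-2-(4-methoxyphenyl)-6-[(E)-2-(4-methoxyphenyl)ethenyl]-2,3-dihydro-1-benzofuran-3-yl]-2,3-dihydro-1-benzofuran-4-yl}trimethylsilane
Product: 28 (2S,3S)-2-(3,4-dihydroxyphenyl)-3-(3,5-dihydroxyphenyl)-6-[(2R,3R)-4-hydroxy-2-(4-hydroxyphenyl)-6-[(E)-2-(4-hydroxyphenyl)ethenyl]-2,3-dihydro-1-benzofuran-3-yl]-2,3-dihydro-1-benzofuran-4-ol (CNP0107857.3), via arylboronic acid 27 (not isolated)
Conditions: BBr3 (15 equiv), CH2Cl2, −78 °C → rt; then NaBO3·4H2O, THF–H2O, 0 °C → rt; pH 5 work-up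
Reagents that add atoms: sodium perborate, O[B-]1(O)OO[B-](O)(O)OO1.[Na+].[Na+]
Why: BBr3 cleaves the seven aryl methyl ethers and replaces the trimethylsilyl group at C4' by boron (ipso-borodesilylation), perborate oxidises the C–B bond of 27 to the C4' hydroxyl at the carbon that held silicon, and the stereocentres should survive because C3 and C3' carry no acidifying group and any reversible ionisation at the benzylic C2 or C2' ether carbon would re-close trans to them.

**Compound list**

1 | 4-bromo-2,6-difluorobenzaldehyde | O=Cc1c(F)cc(Br)cc1F | starting material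
2 | 4-bromo-2-fluoro-6-methoxybenzaldehyde | COc1cc(Br)cc(F)c1C=O | intermediate
3 | 4-methoxybenzyl alcohol | COc1ccc(CO)cc1 | starting material
4 | 4-bromo-2-methoxy-6-[(4-methoxyphenyl)methoxy]benzaldehyde | COc1ccc(COc2cc(Br)cc(OC)c2C=O)cc1 | intermediate
5 | rac-1-{4-bromo-2-methoxy-6-[(4-methoxyphenyl)methoxy]phenyl}-2,2,2-trichloroethan-1-ol | COc1ccc(COc2cc(Br)cc(OC)c2C(O)C(Cl)(Cl)Cl)cc1 | intermediate
6 | 2-{4-bromo-2-methoxy-6-[(4-methoxyphenyl)methoxy]phenyl}acetic acid | COc1ccc(COc2cc(Br)cc(OC)c2CC(=O)O)cc1 | intermediate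
7 | methyl 2-{4-bromo-2-methoxy-6-[(4-methoxyphenyl)methoxy]phenyl}acetate | COc1ccc(COc2cc(Br)cc(OC)c2CC(=O)OC)cc1 | intermediate
8 | methyl 2-diazo-2-{4-bromo-2-methoxy-6-[(4-methoxyphenyl)methoxy]phenyl}acetate | COc1ccc(COc2cc(Br)cc(OC)c2C(=[N+]=[N-])C(=O)OC)cc1 | intermediate
9 | methyl (2R,3S)-6-bromo-4-methoxy-2-(4-methoxyphenyl)-2,3-dihydro-1-benzofuran-3-carboxylate (cis) | Brc1cc(OC)c2c(c1)O[C@@H](c1ccc(OC)cc1)[C@H]2C(=O)OC | intermediate
10 | methyl (2R,3R)-6-bromo-4-methoxy-2-(4-methoxyphenyl)-2,3-dihydro-1-benzofuran-3-carboxylate (trans) | Brc1cc(OC)c2c(c1)O[C@@H](c1ccc(OC)cc1)[C@@H]2C(=O)OC | intermediate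
11 | 4-methoxystyrene | C=Cc1ccc(OC)cc1 | starting material
12 | methyl (2R,3R)-4-methoxy-2-(4-methoxyphenyl)-6-[(E)-2-(4-methoxyphenyl)ethenyl]-2,3-dihydro-1-benzofuran-3-carboxylate | COc1ccc(/C=C/c2cc(OC)c3c(c2)O[C@@H](c2ccc(OC)cc2)[C@@H]3C(=O)OC)cc1 | intermediate
13 | (2R,3R)-4-methoxy-2-(4-methoxyphenyl)-6-[(E)-2-(4-methoxyphenyl)ethenyl]-2,3-dihydro-1-benzofuran-3-carbaldehyde | COc1ccc(/C=C/c2cc(OC)c3c(c2)O[C@@H](c2ccc(OC)cc2)[C@@H]3C=O)cc1 | intermediate
14 | (2R,3R)-3-ethynyl-4-methoxy-2-(4-methoxyphenyl)-6-[(E)-2-(4-methoxyphenyl)ethenyl]-2,3-dihydro-1-benzofuran | COc1ccc(/C=C/c2cc(OC)c3c(c2)O[C@@H](c2ccc(OC)cc2)[C@@H]3C#C)cc1 | intermediate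
15 | 3,5-dimethoxybenzaldehyde | COc1cc(C=O)cc(OC)c1 | starting material
16 | trimethylsilylacetylene | C#C[Si](C)(C)C | starting material
17 | (1R)-1-(3,5-dimethoxyphenyl)-3-(trimethylsilyl)prop-2-yn-1-ol | O[C@@H](C#C[Si](C)(C)C)c1cc(OC)cc(OC)c1 | intermediate
18 | (1R)-1-(3,5-dimethoxyphenyl)-3-(trimethylsilyl)prop-2-yn-1-yl methanesulfonate | CS(=O)(=O)O[C@@H](C#C[Si](C)(C)C)c1cc(OC)cc(OC)c1 | intermediate
19 | 3,4-dimethoxybenzaldehyde | COc1ccc(C=O)cc1OC | starting material
20 | (aS)-ethyl[3-(3,5-dimethoxyphenyl)-1-(trimethylsilyl)propa-1,2-dien-1-yl]zinc | CC[Zn]C([Si](C)(C)C)=[C@@]=C([H])c1cc(OC)cc(OC)c1 | intermediate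
21 | (1S,2S)-1-(3,4-dimethoxyphenyl)-2-(3,5-dimethoxyphenyl)-4-(trimethylsilyl)but-3-yn-1-ol | O[C@H](c1ccc(OC)c(OC)c1)[C@@H](c1cc(OC)cc(OC)c1)C#C[Si](C)(C)C | intermediate
22 | (1S,2S)-1-(3,4-dimethoxyphenyl)-2-(3,5-dimethoxyphenyl)-4-(trimethylsilyl)but-3-yn-1-yl formate | O=CO[C@H](c1ccc(OC)c(OC)c1)[C@@H](c1cc(OC)cc(OC)c1)C#C[Si](C)(C)C | intermediate
23 | {(3S,4S)-4-[(2,2-dichloroethenyl)oxy]-4-(3,4-dimethoxyphenyl)-3-(3,5-dimethoxyphenyl)but-1-yn-1-yl}trimethylsilane | ClC(Cl)=CO[C@H](c1ccc(OC)c(OC)c1)[C@@H](c1cc(OC)cc(OC)c1)C#C[Si](C)(C)C | intermediate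
24 | ({[(1S,2S)-1-(3,4-dimethoxyphenyl)-2-(3,5-dimethoxyphenyl)-4-(trimethylsilyl)but-3-yn-1-yl]oxy}ethynyl)lithium | [Li]C#CO[C@H](c1ccc(OC)c(OC)c1)[C@@H](c1cc(OC)cc(OC)c1)C#C[Si](C)(C)C | intermediate
25 | {(3S,4S)-4-(3,4-dimethoxyphenyl)-3-(3,5-dimethoxyphenyl)-4-(ethynyloxy)but-1-yn-1-yl}trimethylsilane | C#CO[C@H](c1ccc(OC)c(OC)c1)[C@@H](c1cc(OC)cc(OC)c1)C#C[Si](C)(C)C | intermediate
26 | {(2S,3S)-2-(3,4-dimethoxyphenyl)-3-(3,5-dimethoxyphenyl)-6-[(2R,3R)-4-methoxy-2-(4-methoxyphenyl)-6-[(E)-2-(4-methoxyphenyl)ethenyl]-2,3-dihydro-1-benzofuran-3-yl]-2,3-dihydro-1-benzofuran-4-yl}trimethylsilane | COc1ccc(/C=C/c2cc(OC)c3c(c2)O[C@@H](c2ccc(OC)cc2)[C@@H]3c2cc([Si](C)(C)C)c3c(c2)O[C@H](c2ccc(OC)c(OC)c2)[C@H]3c2cc(OC)cc(OC)c2)cc1 | intermediate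
27 | {(2S,3S)-2-(3,4-dihydroxyphenyl)-3-(3,5-dihydroxyphenyl)-6-[(2R,3R)-4-hydroxy-2-(4-hydroxyphenyl)-6-[(E)-2-(4-hydroxyphenyl)ethenyl]-2,3-dihydro-1-benzofuran-3-yl]-2,3-dihydro-1-benzofuran-4-yl}boronic acid | Oc1ccc(/C=C/c2cc(O)c3c(c2)O[C@@H](c2ccc(O)cc2)[C@@H]3c2cc(B(O)O)c3c(c2)O[C@H](c2ccc(O)c(O)c2)[C@H]3c2cc(O)cc(O)c2)cc1 | intermediate
28 | (2S,3S)-2-(3,4-dihydroxyphenyl)-3-(3,5-dihydroxyphenyl)-6-[(2R,3R)-4-hydroxy-2-(4-hydroxyphenyl)-6-[(E)-2-(4-hydroxyphenyl)ethenyl]-2,3-dihydro-1-benzofuran-3-yl]-2,3-dihydro-1-benzofuran-4-ol | Oc1ccc(/C=C/c2cc(O)c3c(c2)O[C@@H](c2ccc(O)cc2)[C@@H]3c2cc(O)c3c(c2)O[C@H](c2ccc(O)c(O)c2)[C@H]3c2cc(O)cc(O)c2)cc1 | target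

**Step count**

Total: 18 steps. Longest linear sequence: 12 steps (steps 1–10, 17, 18); the diyne branch is steps 11–16.

**Steps most likely to fail**

Step 17 (cyclotrimerisation with an ethynyl ether terminus). The ethynyl ether may fragment (retro-ene loss of ketene, or ionisation at the electron-rich benzylic carbon) before it is engaged by ruthenium. The diyne may also oligomerise faster than it captures 14, or 14 may insert with the wrong orientation. The fallback uses known chemistry, sets out from alcohol 21 and alkyne 14, and returns at 26. Alcohol 21 is silylated with chloro(ethynyl)dimethylsilane and imidazole in CH2Cl2 to the ethynyl(dimethyl)silyl ether F1. Cyclotrimerisation of this silicon-tethered diyne with 14 under Cp*RuCl(cod) (ClCH2CH2Cl, 20–60 °C, no longer limited by a heat-sensitive group) should give the benzo-fused oxasiline F2 with the same meta orientation. Tamao oxidation (H2O2, KF, KHCO3, THF–MeOH) then cleaves the aryl–silicon bond of the cyclic alkoxysilane and leaves the C4' trimethylsilyl group, giving the phenol alcohol F3. Acid-catalysed cyclodehydration (TsOH cat., CH2Cl2, 0 °C) through the 3,4-dimethoxybenzylic cation closes O1'–C2' trans to C3' and delivers 26.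

Step 18 (demethylation, borodesilylation, oxidation). Acid formed on quenching may ionise the benzylic ether carbons and drive attack of the electron-rich C5' on the protonated stilbene. Exchange of silicon for boron at the hindered C4' may stall or end in protodesilylation, and the free catechol may be over-oxidised. The fallback removes the stilbene from the acid step; it sets out from bromo ester 10 and returns at 28. Ester 10 is taken through the conditions of step 10 to the bromo alkyne F4. Cycloaddition of F4 with 25 as in step 17 gives the bromo arylsilane F5. BBr3 followed by oxidation (an amine N-oxide in place of perborate if the catechol suffers) gives the bromo heptaphenol F6. Suzuki–Miyaura coupling of F6 with (E)-2-(4-hydroxyphenyl)ethenylboronic acid pinacol ester (Pd(dppf)Cl2, K3PO4, dioxane–H2O, 80 °C) installs the stilbene last and gives 28.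

Step 13 (allenylzinc addition). The aryl-substituted allenylpalladium or allenylzinc may racemise before it adds, the anti preference may erode with an aromatic aldehyde, or the mesylate may ionise. The fallback separates enantiomers instead of relying on chirality transfer; it sets out from 16 and 19 and returns at 21. Alkyne 16 is converted with EtMgBr into its Grignard reagent and coupled with 3,5-dimethoxybenzyl bromide (CuBr cat., THF) to [3-(3,5-dimethoxyphenyl)prop-1-yn-1-yl]trimethylsilane F7. Deprotonation (n-BuLi, THF, −78 °C), transmetalation with ZnBr2 and addition to 19 through the same cyclic SE2' transition state should give the racemic anti alcohol F8. Preparative chromatography on a chiral stationary phase then provides the (1S,2S)-enantiomer 21.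

**Further compounds**

F1 | step 17 | {[(1S,2S)-1-(3,4-dimethoxyphenyl)-2-(3,5-dimethoxyphenyl)-4-(trimethylsilyl)but-3-yn-1-yl]oxy}(ethynyl)dimethylsilane | C#C[Si](C)(C)O[C@H](c1ccc(OC)c(OC)c1)[C@@H](c1cc(OC)cc(OC)c1)C#C[Si](C)(C)C
F2 | step 17 | (3S,4S)-3-(3,4-dimethoxyphenyl)-4-(3,5-dimethoxyphenyl)-7-[(2R,3R)-4-methoxy-2-(4-methoxyphenyl)-6-[(E)-2-(4-methoxyphenyl)ethenyl]-2,3-dihydro-1-benzofuran-3-yl]-1,1-dimethyl-5-(trimethylsilyl)-3,4-dihydro-1H-2,1-benzoxasiline | COc1ccc(/C=C/c2cc(OC)c3c(c2)O[C@@H](c2ccc(OC)cc2)[C@@H]3c2cc([Si](C)(C)C)c3c(c2)[Si](C)(C)O[C@H](c2ccc(OC)c(OC)c2)[C@H]3c2cc(OC)cc(OC)c2)cc1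
F3 | step 17 | 2-[(1S,2S)-2-(3,4-dimethoxyphenyl)-1-(3,5-dimethoxyphenyl)-2-hydroxyethyl]-5-[(2R,3R)-4-methoxy-2-(4-methoxyphenyl)-6-[(E)-2-(4-methoxyphenyl)ethenyl]-2,3-dihydro-1-benzofuran-3-yl]-3-(trimethylsilyl)phenol | COc1ccc(/C=C/c2cc(OC)c3c(c2)O[C@@H](c2ccc(OC)cc2)[C@@H]3c2cc(O)c([C@H](c3cc(OC)cc(OC)c3)[C@H](O)c3ccc(OC)c(OC)c3)c([Si](C)(C)C)c2)cc1
F4 | step 18 | (2R,3R)-6-bromo-3-ethynyl-4-methoxy-2-(4-methoxyphenyl)-2,3-dihydro-1-benzofuran | Brc1cc(OC)c2c(c1)O[C@@H](c1ccc(OC)cc1)[C@@H]2C#C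
F5 | step 18 | {(2S,3S)-6-[(2R,3R)-6-bromo-4-methoxy-2-(4-methoxyphenyl)-2,3-dihydro-1-benzofuran-3-yl]-2-(3,4-dimethoxyphenyl)-3-(3,5-dimethoxyphenyl)-2,3-dihydro-1-benzofuran-4-yl}trimethylsilane | Brc1cc(OC)c2c(c1)O[C@@H](c1ccc(OC)cc1)[C@@H]2c1cc([Si](C)(C)C)c2c(c1)O[C@H](c1ccc(OC)c(OC)c1)[C@H]2c1cc(OC)cc(OC)c1
F6 | step 18 | (2S,3S)-6-[(2R,3R)-6-bromo-4-hydroxy-2-(4-hydroxyphenyl)-2,3-dihydro-1-benzofuran-3-yl]-2-(3,4-dihydroxyphenyl)-3-(3,5-dihydroxyphenyl)-2,3-dihydro-1-benzofuran-4-ol | Brc1cc(O)c2c(c1)O[C@@H](c1ccc(O)cc1)[C@@H]2c1cc(O)c2c(c1)O[C@H](c1ccc(O)c(O)c1)[C@H]2c1cc(O)cc(O)c1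
F7 | step 13 | [3-(3,5-dimethoxyphenyl)prop-1-yn-1-yl]trimethylsilane | COc1cc(CC#C[Si](C)(C)C)cc(OC)c1
F8 | step 13 | rac-(1S,2S)-1-(3,4-dimethoxyphenyl)-2-(3,5-dimethoxyphenyl)-4-(trimethylsilyl)but-3-yn-1-ol (racemic anti) | O[C@H](c1ccc(OC)c(OC)c1)[C@@H](c1cc(OC)cc(OC)c1)C#C[Si](C)(C)C.O[C@@H](c1ccc(OC)c(OC)c1)[C@H](c1cc(OC)cc(OC)c1)C#C[Si](C)(C)C
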